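**Strategy.** Plicatic acid is read as D-tartaric acid whose carbinol carbons C3 and C2 are bridged by C4H2, ring A and C1H(ring C). Everything rests on the C1–C2 disconnection. C1 is doubly benzylic and lies para to the C6 methoxy group of ring A and to O4' of ring C, so a C1–O bond ionises easily. The precursor is a 1-arylisochroman (C1–O–C3) that carries a silyl ketene acetal at C2. Catalytic Me3SiOTf opens the heterocycle to a planar diarylmethyl cation and C2 captures it. One stereoconvergent operation delivers the tetralin ring, C1, C2 and the free C3 hydroxyl under control of C3 alone.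

Key step: step 7

Remark: atom numbers are those of the tetralin of the target. Ring A is its benzo ring, ring B the carbocycle C1–C4, and ring C the pendant aryl group. Centres written RS (acetal carbon of 7 and 8, C1 of 9–11) are uncontrolled mixtures that steps 5 and 7 planarise. The stereoretentive course known for isopropylidene tartrate enolates is assumed to hold for the arylmethylidene acetal 4.

Step 1
Reactants: 1 3,4-dihydroxy-5-methoxybenzaldehyde
Product: 2 3,4-bis(benzyloxy)-5-methoxybenzaldehyde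
Conditions: BnBr, K2CO3, DMF, 60 °C
Reagents that add atoms: benzyl bromide, BrCc1ccccc1
Why: Williamson etherification of both phenols installs benzyl groups that should survive every later step and leave together in step 9.

Step 2
Reactants: 2 3,4-bis(benzyloxy)-5-methoxybenzaldehyde; 3 dibenzyl (2S,3S)-2,3-dihydroxybutanedioate (dibenzyl D-tartrate)
Product: 4 dibenzyl (4S,5S)-2-[3,4-bis(benzyloxy)-5-methoxyphenyl]-1,3-dioxolane-4,5-dicarboxylate
Conditions: TsOH·H2O (5 mol %), toluene, reflux, Dean–Stark trap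
Reagents that add atoms: none
Why: Acid-catalysed acetalisation with azeotropic removal of water leaves both carbinol centres untouched, and because the diol is C2-symmetric the acetal carbon, the future C1, is not yet a stereocentre.

Step 3
Reactants: 5 [4-(benzyloxy)-3-methoxyphenyl]methanol
Product: 6 1-(benzyloxy)-4-(bromomethyl)-2-methoxybenzene
Conditions: PBr3, Et2O, 0 °C
Reagents that add atoms: phosphorus tribromide, BrP(Br)Br
Why: Bromination of an electron-rich benzylic alcohol through its phosphite ester gives the reactive C4 electrophile, which is used without storage.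

Step 4
Reactants: 4 dibenzyl (4S,5S)-2-[3,4-bis(benzyloxy)-5-methoxyphenyl]-1,3-dioxolane-4,5-dicarboxylate; 6 1-(benzyloxy)-4-(bromomethyl)-2-methoxybenzene
Product: 8 dibenzyl (2RS,4S,5S)-4-[4-(benzyloxy)-3-methoxybenzyl]-2-[3,4-bis(benzyloxy)-5-methoxyphenyl]-1,3-dioxolane-4,5-dicarboxylate, via lithium enolate 7 (not isolated)
Conditions: LiN(iPr)2, THF–DMPU, −78 °C; then 6, −78 → −30 °C
Reagents that add atoms: lithium diisopropylamide, [Li+].CC(C)[N-]C(C)C (lithium of 7 only)
Why: In this alkylation of a tartrate acetal enolate the β C–O bond is held in the ring orthogonal to the enolate π system, so β-elimination is suppressed, and such enolates react with retention, the bromide entering on the face the proton left (cis to the neighbouring ester, here also anti to the 2-aryl group), which sets the quaternary centre C3.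

Step 5
Reactants: 8 dibenzyl (2RS,4S,5S)-4-[4-(benzyloxy)-3-methoxybenzyl]-2-[3,4-bis(benzyloxy)-5-methoxyphenyl]-1,3-dioxolane-4,5-dicarboxylate
Product: 9 benzyl (1RS,3S)-7-(benzyloxy)-1-[3,4-bis(benzyloxy)-5-methoxyphenyl]-3-[(1S)-2-(benzyloxy)-1-hydroxy-2-oxoethyl]-6-methoxy-3,4-dihydro-1H-isochromene-3-carboxylate
Conditions: BF3·OEt2 (20 mol %), CH2Cl2, −40 → 0 °C
Reagents that add atoms: none
Why: In this oxa-Pictet–Spengler cyclisation from a cyclic acetal, BF3 binds the less hindered oxygen on C2 and the aryl-stabilised oxocarbenium ion left on the C3 oxygen is attacked by ring A at C8a, para to the methoxy group (6-endo-trig Friedel–Crafts closure), while the uncontrolled configuration at C1 is irrelevant because step 7 planarises it.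

Step 6
Reactants: 9 benzyl (1RS,3S)-7-(benzyloxy)-1-[3,4-bis(benzyloxy)-5-methoxyphenyl]-3-[(1S)-2-(benzyloxy)-1-hydroxy-2-oxoethyl]-6-methoxy-3,4-dihydro-1H-isochromene-3-carboxylate
Product: 10 benzyl (1RS,3S)-7-(benzyloxy)-1-[3,4-bis(benzyloxy)-5-methoxyphenyl]-3-[(1S)-1,2-bis(benzyloxy)-2-oxoethyl]-6-methoxy-3,4-dihydro-1H-isochromene-3-carboxylate
Conditions: BnBr, Ag2O, 4 Å molecular sieves, CH2Cl2, rt, dark
Reagents that add atoms: benzyl bromide, BrCc1ccccc1
Why: Silver-oxide-mediated Williamson benzylation under neutral conditions caps the C2 hydroxyl without forming a free alkoxide, which could trigger retro-aldol cleavage of C2–C3, so that after step 7 the C3 hydroxyl is the only free one.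

Step 7
Reactants: 10 benzyl (1RS,3S)-7-(benzyloxy)-1-[3,4-bis(benzyloxy)-5-methoxyphenyl]-3-[(1S)-1,2-bis(benzyloxy)-2-oxoethyl]-6-methoxy-3,4-dihydro-1H-isochromene-3-carboxylate
Product: 13 dibenzyl (1S,2S,3S)-2,7-bis(benzyloxy)-1-[3,4-bis(benzyloxy)-5-methoxyphenyl]-3-hydroxy-6-methoxy-1,2,3,4-tetrahydronaphthalene-2,3-dicarboxylate, via silyl ketene acetal 11 (not isolated), via tetralin silyl ether 12 (not isolated)
Conditions: LiN(iPr)2, Me3SiCl (internal quench), THF, −78 °C; evaporation, pentane, filtration; Me3SiOTf (10 mol %), 2,6-di-tert-butyl-4-methylpyridine (5 mol %), CH2Cl2, −78 → −30 °C; then 1 M HCl, THF, 0 °C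
Reagents that add atoms: chlorotrimethylsilane, C[Si](C)(C)Cl (silyl group of 11 and 12 only)
Why: LiN(iPr)2 with Me3SiCl as internal quench converts the glycolate-type ester of 10 into ketene acetal 11 before the C3 oxygen can be eliminated, and catalytic Me3SiOTf then silylates the ring oxygen and ionises the C1–O bond to a diarylmethyl cation stabilised by the para C6 methoxy group of ring A and the para C4' benzyloxy group of ring C; C2 attacks it, the silyl group ends on the C3 oxygen (12), and dilute acid frees 13. The closest known reaction type is the Mukaiyama-type SN1 alkylation of silyl ketene acetals with benzhydryl ethers under silyl triflate catalysis. Ring B closes in the 6-(enolexo)-exo-trig mode through a chair-like transition state while the isochroman ring opens. C2 is controlled by C3: the C3–O bond lies in the plane of the ketene acetal (least allylic 1,3-strain, opposed C2–O and C3–O dipoles, no σ*C–O antiperiplanar to the forming bond), so the tethered cation reaches only the face that places both carboxyl groups equatorial and the two oxygens trans. C1 is controlled by the preference of ring C for the pseudo-equatorial position, away from the axial C3 silyloxy group, which gives the 1,2-trans relation of aryl group and ester. The step needs facial selectivity only, because both C1 epimers of 10 and both ketene acetal geometries converge on the same ion, return of the cation to oxygen is reversible whereas C–C bond formation is not, and C2 is the only enolisable carbon.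

Step 8
Reactants: 13 dibenzyl (1S,2S,3S)-2,7-bis(benzyloxy)-1-[3,4-bis(benzyloxy)-5-methoxyphenyl]-3-hydroxy-6-methoxy-1,2,3,4-tetrahydronaphthalene-2,3-dicarboxylate
Product: 14 benzyl (1S,2S,3R)-2,7-bis(benzyloxy)-1-[3,4-bis(benzyloxy)-5-methoxyphenyl]-3-hydroxy-3-(hydroxymethyl)-6-methoxy-1,2,3,4-tetrahydronaphthalene-2-carboxylate
Conditions: BH3·SMe2, NaBH4 (5 mol %), THF, 0 °C → rt; aqueous work-up
Reagents that add atoms: none
Why: In this hydroxyl-directed borane reduction of an α-hydroxy ester the C3 alkoxyborane delivers hydride to its own ester through a five-membered chelate, whereas the C2 ester has no free hydroxyl beside it and is shielded by ring C, and no stereocentre is touched.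

Step 9
Reactants: 14 benzyl (1S,2S,3R)-2,7-bis(benzyloxy)-1-[3,4-bis(benzyloxy)-5-methoxyphenyl]-3-hydroxy-3-(hydroxymethyl)-6-methoxy-1,2,3,4-tetrahydronaphthalene-2-carboxylate
Product: 15 plicatic acid, (1S,2S,3R)-1-(3,4-dihydroxy-5-methoxyphenyl)-2,3,7-trihydroxy-3-(hydroxymethyl)-6-methoxy-1,2,3,4-tetrahydronaphthalene-2-carboxylic acid
Conditions: H2 (1 atm), Pd(OH)2/C, THF–MeOH, rt
Reagents that add atoms: none
Why: Catalytic hydrogenolysis removes the four benzyl ethers and the benzyl ester in one operation, while the skeleton holds no benzylic C–O bond and the stereocentres are not affected.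

**Compound list**

1 | 3,4-dihydroxy-5-methoxybenzaldehyde | COc1cc(C=O)cc(O)c1O | starting material
2 | 3,4-bis(benzyloxy)-5-methoxybenzaldehyde | COc1cc(C=O)cc(OCc2ccccc2)c1OCc1ccccc1 | intermediate
3 | dibenzyl (2S,3S)-2,3-dihydroxybutanedioate (dibenzyl D-tartrate) | O=C(OCc1ccccc1)[C@@H](O)[C@H](O)C(=O)OCc1ccccc1 | starting material
4 | dibenzyl (4S,5S)-2-[3,4-bis(benzyloxy)-5-methoxyphenyl]-1,3-dioxolane-4,5-dicarboxylate | O=C(OCc1ccccc1)[C@H]1OC(c2cc(OC)c(OCc3ccccc3)c(OCc3ccccc3)c2)O[C@@H]1C(=O)OCc1ccccc1 | intermediate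
5 | [4-(benzyloxy)-3-methoxyphenyl]methanol | COc1cc(CO)ccc1OCc1ccccc1 | starting material
6 | 1-(benzyloxy)-4-(bromomethyl)-2-methoxybenzene | COc1cc(CBr)ccc1OCc1ccccc1 | intermediate
7 | lithium enolate of 4 (one ester-bearing ring carbon planar, the other still S, acetal carbon RS) | [Li+].[O-]C(OCc1ccccc1)=C1OC(c2cc(OC)c(OCc3ccccc3)c(OCc3ccccc3)c2)O[C@@H]1C(=O)OCc1ccccc1 | intermediate
8 | dibenzyl (2RS,4S,5S)-4-[4-(benzyloxy)-3-methoxybenzyl]-2-[3,4-bis(benzyloxy)-5-methoxyphenyl]-1,3-dioxolane-4,5-dicarboxylate | O=C(OCc1ccccc1)[C@@]1(Cc2ccc(OCc3ccccc3)c(OC)c2)OC(c2cc(OC)c(OCc3ccccc3)c(OCc3ccccc3)c2)O[C@@H]1C(=O)OCc1ccccc1 | intermediate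
9 | benzyl (1RS,3S)-7-(benzyloxy)-1-[3,4-bis(benzyloxy)-5-methoxyphenyl]-3-[(1S)-2-(benzyloxy)-1-hydroxy-2-oxoethyl]-6-methoxy-3,4-dihydro-1H-isochromene-3-carboxylate | O=C(OCc1ccccc1)[C@]1(Cc2cc(OC)c(OCc3ccccc3)cc2C(c2cc(OC)c(OCc3ccccc3)c(OCc3ccccc3)c2)O1)[C@H](O)C(=O)OCc1ccccc1 | intermediate
10 | benzyl (1RS,3S)-7-(benzyloxy)-1-[3,4-bis(benzyloxy)-5-methoxyphenyl]-3-[(1S)-1,2-bis(benzyloxy)-2-oxoethyl]-6-methoxy-3,4-dihydro-1H-isochromene-3-carboxylate | O=C(OCc1ccccc1)[C@]1(Cc2cc(OC)c(OCc3ccccc3)cc2C(c2cc(OC)c(OCc3ccccc3)c(OCc3ccccc3)c2)O1)[C@H](OCc1ccccc1)C(=O)OCc1ccccc1 | intermediate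
11 | benzyl (1RS,3S)-7-(benzyloxy)-1-[3,4-bis(benzyloxy)-5-methoxyphenyl]-3-[1,2-bis(benzyloxy)-2-(trimethylsilyloxy)ethenyl]-6-methoxy-3,4-dihydro-1H-isochromene-3-carboxylate (alkene geometry not controlled) | O=C(OCc1ccccc1)[C@]1(Cc2cc(OC)c(OCc3ccccc3)cc2C(c2cc(OC)c(OCc3ccccc3)c(OCc3ccccc3)c2)O1)C(OCc1ccccc1)=C(OCc1ccccc1)O[Si](C)(C)C | intermediate
12 | dibenzyl (1S,2S,3S)-2,7-bis(benzyloxy)-1-[3,4-bis(benzyloxy)-5-methoxyphenyl]-6-methoxy-3-(trimethylsilyloxy)-1,2,3,4-tetrahydronaphthalene-2,3-dicarboxylate | COc1cc2c(cc1OCc1ccccc1)[C@H](c1cc(OCc3ccccc3)c(OCc3ccccc3)c(OC)c1)[C@@](OCc1ccccc1)(C(=O)OCc1ccccc1)[C@](O[Si](C)(C)C)(C(=O)OCc1ccccc1)C2 | intermediate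
13 | dibenzyl (1S,2S,3S)-2,7-bis(benzyloxy)-1-[3,4-bis(benzyloxy)-5-methoxyphenyl]-3-hydroxy-6-methoxy-1,2,3,4-tetrahydronaphthalene-2,3-dicarboxylate | COc1cc2c(cc1OCc1ccccc1)[C@H](c1cc(OCc3ccccc3)c(OCc3ccccc3)c(OC)c1)[C@@](OCc1ccccc1)(C(=O)OCc1ccccc1)[C@](O)(C(=O)OCc1ccccc1)C2 | intermediate
14 | benzyl (1S,2S,3R)-2,7-bis(benzyloxy)-1-[3,4-bis(benzyloxy)-5-methoxyphenyl]-3-hydroxy-3-(hydroxymethyl)-6-methoxy-1,2,3,4-tetrahydronaphthalene-2-carboxylate | COc1cc2c(cc1OCc1ccccc1)[C@H](c1cc(OCc3ccccc3)c(OCc3ccccc3)c(OC)c1)[C@@](OCc1ccccc1)(C(=O)OCc1ccccc1)[C@](O)(CO)C2 | intermediate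
15 | plicatic acid, (1S,2S,3R)-1-(3,4-dihydroxy-5-methoxyphenyl)-2,3,7-trihydroxy-3-(hydroxymethyl)-6-methoxy-1,2,3,4-tetrahydronaphthalene-2-carboxylic acid | COc1cc2c(cc1O)[C@H](c1cc(O)c(O)c(OC)c1)[C@@](O)(C(=O)O)[C@](O)(CO)C2 | target

**Step count.** Total steps: 9. Longest linear sequence: 8 steps (1, 2, 4, 5, 6, 7, 8, 9).

**Steps most likely to fail**

**Step 7.**
- What may go wrong:
  - β-elimination of the C3 oxygen while the ester is enolised, because the C2–C3 bond of 10 rotates freely.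
  - Protonation of the ketene acetal before the C1–O bond ionises.
  - Erosion of facial selectivity at C2 or C1.
- Fallback: enolise while the C3 oxygen is still locked in the dioxolane, and let the acetal carbon exchange both C–O bonds in one flask. The fallback sets out from 8. LiOH (1 equiv) cleaves the less hindered ester on the CH carbon and gives the dioxolane monoacid F1. LiN(iPr)2 (2.2 equiv) and Me3SiCl give the bis(trimethylsilyl) ketene acetal F2, whose β C–O bond is orthogonal to the π system. Me3SiOTf (1.1 equiv) and 2,6-di-tert-butyl-4-methylpyridine in CH2Cl2 then open the acetal. Ring A closes on C1 and C2 displaces the second oxygen, which should give the tris(trimethylsilyl) tetralin F3. Aqueous acid then gives the dihydroxy acid monoester F4. LiBH4 reduces the benzyl ester beside the inert carboxylate to tri-O-benzylplicatic acid F5. Hydrogenolysis as in step 9 comes back to the route at 15.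

**Step 4.**
- What may go wrong:
  - Removal of the α-proton syn to the 2-aryl group, or alkylation syn to it, which would erode the configuration at C3.
  - Fragmentation of the enolate on warming.
- Fallback: use the symmetric isopropylidene acetal, for which stereoretentive alkylation is the standard case, and bring in C1 afterwards. The fallback sets out from 3. 2,2-Dimethoxypropane and TsOH give the tartrate acetonide F6. LiN(iPr)2 gives the acetonide lithium enolate F7, and 6 converts it into the alkylated acetonide F8. Aqueous CF3CO2H gives the benzylated tartrate diol F9. Condensation of F9 with 2 under BF3·OEt2 (acetalisation and oxa-Pictet–Spengler closure in one flask) comes back to the route at 9.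

**Step 8.**
- What may go wrong:
  - Loss of chemoselectivity between the two benzyl esters.
  - Lactonisation of the new primary alkoxide onto the C2 ester, followed by over-reduction.
- Fallback: differentiate by hydrolysis instead of by hydride delivery. The fallback sets out from 13. LiOH (1 equiv) saponifies the less hindered α-hydroxy ester at C3 to the C3 monoacid F10. BH3·THF at 0 °C, which reduces a carboxylic acid faster than any ester, comes back to the route at 14.

**Further compounds**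

F1 | step 7 | dioxolane monoacid, (2RS,4S,5S)-5-[(benzyloxy)carbonyl]-5-[4-(benzyloxy)-3-methoxybenzyl]-2-[3,4-bis(benzyloxy)-5-methoxyphenyl]-1,3-dioxolane-4-carboxylic acid | O=C(OCc1ccccc1)[C@@]1(Cc2ccc(OCc3ccccc3)c(OC)c2)OC(c2cc(OC)c(OCc3ccccc3)c(OCc3ccccc3)c2)O[C@@H]1C(=O)O
F2 | step 7 | bis(trimethylsilyl) ketene acetal, benzyl (2RS,4S)-4-[4-(benzyloxy)-3-methoxybenzyl]-2-[3,4-bis(benzyloxy)-5-methoxyphenyl]-5-[bis(trimethylsilyloxy)methylidene]-1,3-dioxolane-4-carboxylate | O=C(OCc1ccccc1)[C@@]1(Cc2ccc(OCc3ccccc3)c(OC)c2)OC(c2cc(OC)c(OCc3ccccc3)c(OCc3ccccc3)c2)OC1=C(O[Si](C)(C)C)O[Si](C)(C)C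
F3 | step 7 | tris(trimethylsilyl) tetralin, 3-benzyl 2-trimethylsilyl (1S,2S,3S)-7-(benzyloxy)-1-[3,4-bis(benzyloxy)-5-methoxyphenyl]-6-methoxy-2,3-bis(trimethylsilyloxy)-1,2,3,4-tetrahydronaphthalene-2,3-dicarboxylate | COc1cc2c(cc1OCc1ccccc1)[C@H](c1cc(OCc3ccccc3)c(OCc3ccccc3)c(OC)c1)[C@@](O[Si](C)(C)C)(C(=O)O[Si](C)(C)C)[C@](O[Si](C)(C)C)(C(=O)OCc1ccccc1)C2
F4 | step 7 | dihydroxy acid monoester, (1S,2S,3S)-7-(benzyloxy)-3-[(benzyloxy)carbonyl]-1-[3,4-bis(benzyloxy)-5-methoxyphenyl]-2,3-dihydroxy-6-methoxy-1,2,3,4-tetrahydronaphthalene-2-carboxylic acid | COc1cc2c(cc1OCc1ccccc1)[C@H](c1cc(OCc3ccccc3)c(OCc3ccccc3)c(OC)c1)[C@@](O)(C(=O)O)[C@](O)(C(=O)OCc1ccccc1)C2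
F5 | step 7 | tri-O-benzylplicatic acid, (1S,2S,3R)-7-(benzyloxy)-1-[3,4-bis(benzyloxy)-5-methoxyphenyl]-2,3-dihydroxy-3-(hydroxymethyl)-6-methoxy-1,2,3,4-tetrahydronaphthalene-2-carboxylic acid | COc1cc2c(cc1OCc1ccccc1)[C@H](c1cc(OCc3ccccc3)c(OCc3ccccc3)c(OC)c1)[C@@](O)(C(=O)O)[C@](O)(CO)C2
F6 | step 4 | tartrate acetonide, dibenzyl (4S,5S)-2,2-dimethyl-1,3-dioxolane-4,5-dicarboxylate | O=C(OCc1ccccc1)[C@H]1OC(C)(C)O[C@@H]1C(=O)OCc1ccccc1
F7 | step 4 | acetonide lithium enolate (one ring carbon planar, the other still S) | [Li+].[O-]C(OCc1ccccc1)=C1OC(C)(C)O[C@@H]1C(=O)OCc1ccccc1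
F8 | step 4 | alkylated acetonide, dibenzyl (4S,5S)-4-[4-(benzyloxy)-3-methoxybenzyl]-2,2-dimethyl-1,3-dioxolane-4,5-dicarboxylate | O=C(OCc1ccccc1)[C@@]1(Cc2ccc(OCc3ccccc3)c(OC)c2)OC(C)(C)O[C@@H]1C(=O)OCc1ccccc1
F9 | step 4 | benzylated tartrate diol, dibenzyl (2S,3S)-2-[4-(benzyloxy)-3-methoxybenzyl]-2,3-dihydroxybutanedioate | O=C(OCc1ccccc1)[C@@](Cc1ccc(OCc2ccccc2)c(OC)c1)(O)[C@H](O)C(=O)OCc1ccccc1
F10 | step 8 | C3 monoacid, (2S,3S,4S)-3,6-bis(benzyloxy)-3-[(benzyloxy)carbonyl]-4-[3,4-bis(benzyloxy)-5-methoxyphenyl]-2-hydroxy-7-methoxy-1,2,3,4-tetrahydronaphthalene-2-carboxylic acid | COc1cc2c(cc1OCc1ccccc1)[C@H](c1cc(OCc3ccccc3)c(OCc3ccccc3)c(OC)c1)[C@@](OCc1ccccc1)(C(=O)OCc1ccccc1)[C@](O)(C(=O)O)C2
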